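**Retrosynthetic overview**
1. Feature used: in the cyclohexene ring (C1(Me)=C2, C3, C4, C5, C6) the C5 aryl ring with its ortho oxygen, C5, C4 and the C4 ketone carbon are the ten ring atoms of a 7-oxygenated 3,4-dihydrocoumarin, and C1=C2 is an isolated trisubstituted alkene.
2. Endgame (retro): chalcone C=C by Claisen–Schmidt condensation, acetyl group by Stille coupling at an aryl bromide, C4 ketone by opening the lactone with 2,4-bis(methoxymethoxy)phenyllithium.
3. Key disconnection: C1=C2 by ring-closing metathesis of a trans-3-(1-arylallyl)-4-methallyl-dihydrocoumarin. The carbocycle is the only ring formed; the lactone ring comes with the coumarin and is opened afterwards.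
4. Diene: C3–C4 by iridium-catalysed branched allylation of the lactone silyl ketene acetal; C5–C6 by copper/bis(oxazoline)-catalysed conjugate methallylation of a coumarin-3-carboxylate, whose ester is a removable activating group.

Key step: step 9

Remark: for the two catalyst-controlled steps (2 and 8) the ligand antipode that gives the drawn configuration is assumed to be fixed by a small test run; in step 8 one antipode is named for definiteness.

Step 1
Reactants: 1 ethyl 7-hydroxy-2-oxo-2H-chromene-3-carboxylate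
Product: 2 ethyl 7-(methoxymethoxy)-2-oxo-2H-chromene-3-carboxylate
Conditions: MOMCl, iPr2NEt, CH2Cl2, 0 °C → rt
Reagents that add atoms: chloromethyl methyl ether, COCCl
Why: O-alkylation (methoxymethyl protection) of the only phenol; the acetal should survive the bases, organolithiums and metal catalysts used later.

Step 2
Reactants: 2 ethyl 7-(methoxymethoxy)-2-oxo-2H-chromene-3-carboxylate
Product: 3 ethyl (4S)-7-(methoxymethoxy)-4-(2-methylprop-2-en-1-yl)-2-oxochromane-3-carboxylate
Conditions: Cu(OTf)2 (10 mol%), 2,2′-isopropylidenebis(4-tert-butyl-2-oxazoline) (12 mol%, antipode chosen for the drawn configuration), CH2=C(Me)CH2SiMe3, (CF3)2CHOH, CH2Cl2, −40 → 0 °C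
Reagents that add atoms: trimethyl(2-methylallyl)silane, C=C(C)C[Si](C)(C)C
Why: Catalytic enantioselective Hosomi–Sakurai conjugate allylation: the lactone and ester carbonyls chelate the copper–bis(oxazoline) Lewis acid, whose tert-butyl groups leave one face of C4 open to the allylsilane, so C4 should be set as S by the chosen ligand antipode while the fluoro alcohol protonates the copper enolate and takes the silyl group; the epimerisable C3 centre is removed in step 3.

Step 3
Reactants: 3 ethyl (4S)-7-(methoxymethoxy)-4-(2-methylprop-2-en-1-yl)-2-oxochromane-3-carboxylate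
Product: 4 (4S)-7-(methoxymethoxy)-4-(2-methylprop-2-en-1-yl)chroman-2-one
Conditions: LiCl, H2O, DMSO, 150 °C
Reagents that add atoms: none
Why: Krapcho dealkoxycarbonylation (chloride attack on the ethyl group, loss of CO2, protonation of the lactone enolate) under neutral conditions; C4 carries no acidic hydrogen and should keep its configuration.

Step 4
Reactants: 5 4-bromoresorcinol
Product: 6 1-bromo-2,4-bis(methoxymethoxy)benzene
Conditions: MOMCl, iPr2NEt, CH2Cl2, 0 °C → rt
Reagents that add atoms: chloromethyl methyl ether, COCCl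
Why: Double O-alkylation of the two phenols; 6 serves both as precursor of the C3 aryl unit and as source of the aryllithium of step 10.

Step 5
Reactants: 6 1-bromo-2,4-bis(methoxymethoxy)benzene
Product: 8 3-bromo-2,6-bis(methoxymethoxy)benzaldehyde, via [3-bromo-2,6-bis(methoxymethoxy)phenyl]lithium 7 (not isolated)
Conditions: LiN(iPr)2, THF, −78 °C; DMF, −78 → 0 °C; H2O
Reagents that add atoms: N,N-dimethylformamide, CN(C)C=O
Why: Directed ortho-metalation: the amide base removes the proton flanked by the two coordinating methoxymethoxy groups without touching the C–Br bond, and the aryllithium is formylated by DMF.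

Step 6
Reactants: 8 3-bromo-2,6-bis(methoxymethoxy)benzaldehyde
Product: 10 rac-tert-butyl 1-[3-bromo-2,6-bis(methoxymethoxy)phenyl]prop-2-en-1-yl carbonate, via bromomagnesium alkoxide 9 (not isolated)
Conditions: CH2=CHMgBr, THF, −78 → 0 °C; Boc2O, 0 °C → rt
Reagents that add atoms: vinylmagnesium bromide, C=C[Mg]Br; di-tert-butyl dicarbonate, CC(C)(C)OC(=O)OC(=O)OC(C)(C)C
Why: Grignard 1,2-addition to the aldehyde and acylation of the alkoxide in the same flask; the carbinol centre is racemic on purpose, because it is erased in the π-allyl complex of step 8.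

Step 7
Reactants: 4 (4S)-7-(methoxymethoxy)-4-(2-methylprop-2-en-1-yl)chroman-2-one
Product: 12 tert-butyl{[(4S)-7-(methoxymethoxy)-4-(2-methylprop-2-en-1-yl)-4H-chromen-2-yl]oxy}dimethylsilane, via lithium enolate 11 (not isolated)
Conditions: LiN(SiMe3)2, THF, −78 °C; TBSCl, DMPU, −78 → 0 °C; non-aqueous work-up, used crude
Reagents that add atoms: tert-butyldimethylsilyl chloride, CC(C)(C)[Si](C)(C)Cl
Why: Kinetic enolisation of the lactone and O-silylation in a dipolar medium give the silyl ketene acetal; the enolate is kept cold to avoid phenoxide loss, and C4 is not involved.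

Step 8
Reactants: 12 tert-butyl{[(4S)-7-(methoxymethoxy)-4-(2-methylprop-2-en-1-yl)-4H-chromen-2-yl]oxy}dimethylsilane; 10 rac-tert-butyl 1-[3-bromo-2,6-bis(methoxymethoxy)phenyl]prop-2-en-1-yl carbonate (2 equiv)
Product: 13 (3R,4S)-3-{(1S)-1-[3-bromo-2,6-bis(methoxymethoxy)phenyl]prop-2-en-1-yl}-7-(methoxymethoxy)-4-(2-methylprop-2-en-1-yl)chroman-2-one
Conditions: [Ir(cod)Cl]2 (3 mol%), (R)-BINOL phosphoramidite of 5H-dibenz[b,f]azepine (12 mol%), THF, 25 °C
Reagents that add atoms: none
Why: Iridium-catalysed branched-selective asymmetric allylic alkylation with a silyl ketene acetal: the carbonate ionises with loss of CO2 to a π-allyl iridium complex common to both enantiomers of 10, the phosphoramidite–alkene ligand directs attack to the aryl-bearing terminus and should set that carbon as S, the ketene acetal reacts on the face opposite the C4 methallyl group to give the 3,4-trans lactone (3R), and the tert-butoxide takes the silyl group.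

Step 9
Reactants: 13 (3R,4S)-3-{(1S)-1-[3-bromo-2,6-bis(methoxymethoxy)phenyl]prop-2-en-1-yl}-7-(methoxymethoxy)-4-(2-methylprop-2-en-1-yl)chroman-2-one
Product: 14 (6aR,7S,10aS)-7-[3-bromo-2,6-bis(methoxymethoxy)phenyl]-3-(methoxymethoxy)-9-methyl-6a,7,10,10a-tetrahydro-6H-benzo[c]chromen-6-one
Conditions: second-generation Grubbs catalyst RuCl2(=CHPh)(H2IMes)(PCy3) (5 mol%), CH2Cl2 (0.005 M), 40 °C
Reagents that add atoms: none
Why: Alkene metathesis: the ruthenium benzylidene first exchanges onto the monosubstituted vinyl group, the resulting alkylidene adds across the 1,1-disubstituted methallyl alkene in an intramolecular [2+2] step, and cycloreversion of the ruthenacyclobutane releases the C8=C9 double bond (C1=C2 of the target) and a ruthenium methylidene, ethene leaving as a gas. The closest known reaction type is ring-closing metathesis of a monosubstituted with a 1,1-disubstituted alkene to a 1-methylcyclohexene with an N-heterocyclic-carbene ruthenium catalyst, also with a 2,6-dialkoxyaryl group on the allylic carbon. The one ring that closes is the six-membered carbocycle, formed by joining the two terminal alkene carbons, and it is annulated trans onto the lactone across C6a–C10a. No stereocentre is created; C7, C6a and C10a come from steps 8 and 2 and should not be touched by the neutral catalyst. The step needs cyclisation to win over cross-metathesis and alkene migration: the lactone ring holds the two alkene arms on neighbouring carbons so that the diequatorial conformer brings them together, each arm carries one alkene only, and high dilution suppresses dimerisation. Aryl bromide, acetals and lactone are inert to the catalyst.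

Step 10
Reactants: 14 (6aR,7S,10aS)-7-[3-bromo-2,6-bis(methoxymethoxy)phenyl]-3-(methoxymethoxy)-9-methyl-6a,7,10,10a-tetrahydro-6H-benzo[c]chromen-6-one; 6 1-bromo-2,4-bis(methoxymethoxy)benzene
Product: 16 [(1R,2S,6S)-2-[3-bromo-2,6-bis(methoxymethoxy)phenyl]-6-[2-hydroxy-4-(methoxymethoxy)phenyl]-4-methylcyclohex-3-en-1-yl][2,4-bis(methoxymethoxy)phenyl]methanone, via [2,4-bis(methoxymethoxy)phenyl]lithium 15 (not isolated)
Conditions: 6, n-BuLi, THF, −78 °C; slow addition to 14 (1.05 equiv of 15), THF, −78 °C; AcOH, −78 °C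
Reagents that add atoms: none
Why: Bromine–lithium exchange, then nucleophilic acyl substitution at the aryl lactone: the tetrahedral intermediate expels the phenoxide, and the ketone so formed is flanked by two ring methines and an ortho-substituted aryl ring, so a second addition should be slow at −78 °C, as should aryl–aryl bromine–lithium exchange; the C1 centre (former C6a) is kept.

Step 11
Reactants: 16 [(1R,2S,6S)-2-[3-bromo-2,6-bis(methoxymethoxy)phenyl]-6-[2-hydroxy-4-(methoxymethoxy)phenyl]-4-methylcyclohex-3-en-1-yl][2,4-bis(methoxymethoxy)phenyl]methanone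
Product: 18 1-{3-[(1S,5S,6R)-6-[2,4-bis(methoxymethoxy)benzoyl]-5-[2-hydroxy-4-(methoxymethoxy)phenyl]-3-methylcyclohex-2-en-1-yl]-2,4-bis(methoxymethoxy)phenyl}ethan-1-one, via 1-ethoxyvinyl arene 17 (not isolated)
Conditions: CH2=C(OEt)SnBu3, Pd(PPh3)4 (10 mol%), toluene, 105 °C; then 0.5 M HCl, THF, 0 °C
Reagents that add atoms: tributyl(1-ethoxyvinyl)stannane, CCCC[Sn](CCCC)(CCCC)C(=C)OCC; water, O
Why: Stille coupling of the aryl bromide with an acetyl anion equivalent, then brief cold hydrolysis of the very labile α-ethoxystyrene, which should leave the aryl acetals and the ring alkene intact; no stereocentre is involved.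

Step 12
Reactants: 19 2,4-dihydroxybenzaldehyde
Product: 20 2,4-bis(methoxymethoxy)benzaldehyde
Conditions: MOMCl, iPr2NEt, CH2Cl2, 0 → 40 °C
Reagents that add atoms: chloromethyl methyl ether, COCCl
Why: Double O-alkylation; excess reagent and warming are used because the 2-hydroxyl is hydrogen-bonded to the aldehyde.

Step 13
Reactants: 18 1-{3-[(1S,5S,6R)-6-[2,4-bis(methoxymethoxy)benzoyl]-5-[2-hydroxy-4-(methoxymethoxy)phenyl]-3-methylcyclohex-2-en-1-yl]-2,4-bis(methoxymethoxy)phenyl}ethan-1-one; 20 2,4-bis(methoxymethoxy)benzaldehyde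
Product: 21 (E)-1-{3-[(1S,5S,6R)-6-[2,4-bis(methoxymethoxy)benzoyl]-5-[2-hydroxy-4-(methoxymethoxy)phenyl]-3-methylcyclohex-2-en-1-yl]-2,4-bis(methoxymethoxy)phenyl}-3-[2,4-bis(methoxymethoxy)phenyl]prop-2-en-1-one
Conditions: KOH (aq.), EtOH, 0 °C → rt
Reagents that add atoms: none
Why: Claisen–Schmidt condensation: the methyl ketone is the only unhindered enolisable site, aldol addition and E1cB dehydration should give the E enone, the protected 2′-oxygen blocks flavanone formation, and the tertiary hydrogen next to the ring ketone is shielded by both aryl-bearing neighbours.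

Step 14
Reactants: 21 (E)-1-{3-[(1S,5S,6R)-6-[2,4-bis(methoxymethoxy)benzoyl]-5-[2-hydroxy-4-(methoxymethoxy)phenyl]-3-methylcyclohex-2-en-1-yl]-2,4-bis(methoxymethoxy)phenyl}-3-[2,4-bis(methoxymethoxy)phenyl]prop-2-en-1-one
Product: 23 (E)-1-{3-[(1S,5S,6R)-6-(2,4-dihydroxybenzoyl)-5-(2,4-dihydroxyphenyl)-3-methylcyclohex-2-en-1-yl]-2,4-dihydroxyphenyl}-3-(2,4-dihydroxyphenyl)prop-2-en-1-one, via octakis(trimethylsilyl) ether 22 (not isolated)
Conditions: TMSOTf (excess), 2,2′-bipyridyl (excess), MeCN, 0 °C → rt; then H2O, rt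
Reagents that add atoms: none
Why: Silyl triflate/bipyridyl cleavage of aryl methoxymethyl ethers to aryl trimethylsilyl ethers, hydrolysed by water at neutral pH; the buffered aprotic medium is chosen because protic acid could hydrate the C1=C2 alkene or ketalise the C4 ketone with the two flanking phenols, and no stereocentre is touched.

**Compound list**
1 | ethyl 7-hydroxy-2-oxo-2H-chromene-3-carboxylate | CCOC(=O)C1=Cc2ccc(O)cc2OC1=O | starting material
2 | ethyl 7-(methoxymethoxy)-2-oxo-2H-chromene-3-carboxylate | CCOC(=O)C1=Cc2ccc(OCOC)cc2OC1=O | intermediate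
3 | ethyl (4S)-7-(methoxymethoxy)-4-(2-methylprop-2-en-1-yl)-2-oxochromane-3-carboxylate (C3 epimerisable, left undefined) | CCOC(=O)C1C(=O)Oc2cc(OCOC)ccc2[C@H]1CC(C)=C | intermediate
4 | (4S)-7-(methoxymethoxy)-4-(2-methylprop-2-en-1-yl)chroman-2-one | O=C1C[C@H](CC(C)=C)c2ccc(OCOC)cc2O1 | intermediate
5 | 4-bromoresorcinol (4-bromobenzene-1,3-diol) | Oc1ccc(Br)c(O)c1 | starting material
6 | 1-bromo-2,4-bis(methoxymethoxy)benzene | COCOc1ccc(Br)c(OCOC)c1 | intermediate
7 | [3-bromo-2,6-bis(methoxymethoxy)phenyl]lithium (not isolated) | [Li]c1c(OCOC)ccc(Br)c1OCOC | intermediate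
8 | 3-bromo-2,6-bis(methoxymethoxy)benzaldehyde | O=Cc1c(OCOC)ccc(Br)c1OCOC | intermediate
9 | bromomagnesium rac-1-[3-bromo-2,6-bis(methoxymethoxy)phenyl]prop-2-en-1-olate (not isolated) | C=CC(O[Mg]Br)c1c(OCOC)ccc(Br)c1OCOC | intermediate
10 | rac-tert-butyl 1-[3-bromo-2,6-bis(methoxymethoxy)phenyl]prop-2-en-1-yl carbonate | C=CC(OC(=O)OC(C)(C)C)c1c(OCOC)ccc(Br)c1OCOC | intermediate
11 | lithium (4S)-7-(methoxymethoxy)-4-(2-methylprop-2-en-1-yl)-4H-chromen-2-olate (not isolated) | [Li]OC1=C[C@H](CC(C)=C)c2ccc(OCOC)cc2O1 | intermediate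
12 | tert-butyl{[(4S)-7-(methoxymethoxy)-4-(2-methylprop-2-en-1-yl)-4H-chromen-2-yl]oxy}dimethylsilane | CC(C)(C)[Si](C)(C)OC1=C[C@H](CC(C)=C)c2ccc(OCOC)cc2O1 | intermediate
13 | (3R,4S)-3-{(1S)-1-[3-bromo-2,6-bis(methoxymethoxy)phenyl]prop-2-en-1-yl}-7-(methoxymethoxy)-4-(2-methylprop-2-en-1-yl)chroman-2-one (3,4-trans) | C=C[C@H](c1c(OCOC)ccc(Br)c1OCOC)[C@@H]1C(=O)Oc2cc(OCOC)ccc2[C@H]1CC(C)=C | intermediate
14 | (6aR,7S,10aS)-7-[3-bromo-2,6-bis(methoxymethoxy)phenyl]-3-(methoxymethoxy)-9-methyl-6a,7,10,10a-tetrahydro-6H-benzo[c]chromen-6-one (trans ring fusion) | CC1=C[C@H](c2c(OCOC)ccc(Br)c2OCOC)[C@@H]2C(=O)Oc3cc(OCOC)ccc3[C@H]2C1 | intermediate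
15 | [2,4-bis(methoxymethoxy)phenyl]lithium (not isolated) | [Li]c1ccc(OCOC)cc1OCOC | intermediate
16 | [(1R,2S,6S)-2-[3-bromo-2,6-bis(methoxymethoxy)phenyl]-6-[2-hydroxy-4-(methoxymethoxy)phenyl]-4-methylcyclohex-3-en-1-yl][2,4-bis(methoxymethoxy)phenyl]methanone | CC1=C[C@H](c2c(OCOC)ccc(Br)c2OCOC)[C@H](C(=O)c2ccc(OCOC)cc2OCOC)[C@@H](c2ccc(OCOC)cc2O)C1 | intermediate
17 | 1-ethoxyvinyl analogue of 16, with C(=CH2)OEt in place of Br (not isolated) | CC1=C[C@H](c2c(OCOC)ccc(C(=C)OCC)c2OCOC)[C@H](C(=O)c2ccc(OCOC)cc2OCOC)[C@@H](c2ccc(OCOC)cc2O)C1 | intermediate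
18 | 1-{3-[(1S,5S,6R)-6-[2,4-bis(methoxymethoxy)benzoyl]-5-[2-hydroxy-4-(methoxymethoxy)phenyl]-3-methylcyclohex-2-en-1-yl]-2,4-bis(methoxymethoxy)phenyl}ethan-1-one | CC1=C[C@H](c2c(OCOC)ccc(C(C)=O)c2OCOC)[C@H](C(=O)c2ccc(OCOC)cc2OCOC)[C@@H](c2ccc(OCOC)cc2O)C1 | intermediate
19 | 2,4-dihydroxybenzaldehyde | O=Cc1ccc(O)cc1O | starting material
20 | 2,4-bis(methoxymethoxy)benzaldehyde | O=Cc1ccc(OCOC)cc1OCOC | intermediate
21 | (E)-chalcone of 18 and 20, seven methoxymethyl ethers and one free phenol | CC1=C[C@H](c2c(OCOC)ccc(C(=O)/C=C/c3ccc(OCOC)cc3OCOC)c2OCOC)[C@H](C(=O)c2ccc(OCOC)cc2OCOC)[C@@H](c2ccc(OCOC)cc2O)C1 | intermediate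
22 | octakis(trimethylsilyl) ether of the target (not isolated) | CC1=C[C@H](c2c(O[Si](C)(C)C)ccc(C(=O)/C=C/c3ccc(O[Si](C)(C)C)cc3O[Si](C)(C)C)c2O[Si](C)(C)C)[C@H](C(=O)c2ccc(O[Si](C)(C)C)cc2O[Si](C)(C)C)[C@@H](c2ccc(O[Si](C)(C)C)cc2O[Si](C)(C)C)C1 | intermediate
23 | (E)-1-{3-[(1S,5S,6R)-6-(2,4-dihydroxybenzoyl)-5-(2,4-dihydroxyphenyl)-3-methylcyclohex-2-en-1-yl]-2,4-dihydroxyphenyl}-3-(2,4-dihydroxyphenyl)prop-2-en-1-one | CC1=C[C@H](c2c(O)ccc(C(=O)/C=C/c3ccc(O)cc3O)c2O)[C@H](C(=O)c2ccc(O)cc2O)[C@@H](c2ccc(O)cc2O)C1 | target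

**Step count**
Total: 14 steps. Longest linear sequence: 10 steps (1, 2, 3, 7, 8, 9, 10, 11, 13, 14).

**Steps most likely to fail**

Step 8 (iridium allylation). The allyl terminus is flanked by a 2,6-disubstituted aryl ring and the ketene acetal is β-branched, so carbon–carbon bond formation may be slow. Attack at the unsubstituted terminus, protodesilylation of 12, or a mismatched pairing of the chiral nucleophile with the catalyst could then erode regio- and diastereocontrol. The fallback sets out from 4 and returns at 13. Lactone 4 is reduced with i-Bu2AlH (toluene, −78 °C) to the lactol (4S)-7-(methoxymethoxy)-4-(2-methylprop-2-en-1-yl)chroman-2-ol F1. The alkoxide 9 of step 6 is quenched with water instead of Boc2O to give rac-1-[3-bromo-2,6-bis(methoxymethoxy)phenyl]prop-2-en-1-ol F2. F1, reacting through its ring-opened hydroxy aldehyde, and F2 are joined by iridium/enamine dual catalysis: [Ir(cod)Cl]2, the same phosphoramidite–alkene ligand, (S)-α,α-bis[3,5-bis(trifluoromethyl)phenyl]prolinol trimethylsilyl ether, Zn(OTf)2, 1,2-dichloroethane, 25 °C. The amine sets the α-carbon and the iridium ligand sets the benzylic carbon independently, giving (3R,4S)-3-{(1S)-1-[3-bromo-2,6-bis(methoxymethoxy)phenyl]prop-2-en-1-yl}-7-(methoxymethoxy)-4-(2-methylprop-2-en-1-yl)chroman-2-ol F3. Oxidation of F3 with PhI(OAc)2 and catalytic TEMPO (CH2Cl2, rt) gives 13.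

Step 2 (conjugate methallylation). The 7-alkoxy donor lowers the electrophilicity of C4, so conversion may stall or a poorly face-selective background addition may compete. The fallback sets out from 2 and returns at 4. Enamine-catalysed Michael addition of acetone to 2 (9-amino-9-deoxy-epi-quinidine or 9-amino-9-deoxy-epi-quinine, the one that gives the drawn configuration being chosen by trial; PhCO2H, acetone, rt) should give ethyl (4S)-7-(methoxymethoxy)-2-oxo-4-(2-oxopropyl)chromane-3-carboxylate F4. Krapcho dealkoxycarbonylation (LiCl, H2O, DMSO, 150 °C) gives (4S)-7-(methoxymethoxy)-4-(2-oxopropyl)chroman-2-one F5. Wittig methylenation (Ph3P=CH2 from Ph3PCH3Br and KOtBu, THF, −78 → 0 °C), with the ketone reacting ahead of the aryl lactone, gives 4.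

Step 10 (aryllithium opening). Collapse of the tetrahedral intermediate in the flask may allow a second addition to the ketone, and bromine–lithium exchange at the C7 aryl bromide may compete. The fallback sets out from 14 and returns at 16. Aminolysis of 14 (MeNH(OMe)·HCl, i-PrMgCl, THF, −20 °C) gives (1R,2S,6S)-2-[3-bromo-2,6-bis(methoxymethoxy)phenyl]-6-[2-hydroxy-4-(methoxymethoxy)phenyl]-N-methoxy-N,4-dimethylcyclohex-3-ene-1-carboxamide F6. Its phenol is deprotonated with i-PrMgCl, then 15 is added (THF, −78 → 0 °C). The chelated tetrahedral intermediate should hold until the AcOH quench, which releases 16.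

**Further compounds**
F1 | step 8 | (4S)-7-(methoxymethoxy)-4-(2-methylprop-2-en-1-yl)chroman-2-ol | OC1C[C@H](CC(C)=C)c2ccc(OCOC)cc2O1
F2 | step 8 | rac-1-[3-bromo-2,6-bis(methoxymethoxy)phenyl]prop-2-en-1-ol | C=CC(O)c1c(OCOC)ccc(Br)c1OCOC
F3 | step 8 | (3R,4S)-3-{(1S)-1-[3-bromo-2,6-bis(methoxymethoxy)phenyl]prop-2-en-1-yl}-7-(methoxymethoxy)-4-(2-methylprop-2-en-1-yl)chroman-2-ol | C=C[C@H](c1c(OCOC)ccc(Br)c1OCOC)[C@@H]1C(O)Oc2cc(OCOC)ccc2[C@H]1CC(C)=C
F4 | step 2 | ethyl (4S)-7-(methoxymethoxy)-2-oxo-4-(2-oxopropyl)chromane-3-carboxylate | CCOC(=O)C1C(=O)Oc2cc(OCOC)ccc2[C@H]1CC(C)=O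
F5 | step 2 | (4S)-7-(methoxymethoxy)-4-(2-oxopropyl)chroman-2-one | O=C1C[C@H](CC(C)=O)c2ccc(OCOC)cc2O1
F6 | step 10 | (1R,2S,6S)-2-[3-bromo-2,6-bis(methoxymethoxy)phenyl]-6-[2-hydroxy-4-(methoxymethoxy)phenyl]-N-methoxy-N,4-dimethylcyclohex-3-ene-1-carboxamide | CC1=C[C@H](c2c(OCOC)ccc(Br)c2OCOC)[C@H](C(=O)N(C)OC)[C@@H](c2ccc(OCOC)cc2O)C1
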